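**Plan**

- Retrosynthesis: the aryl esters on O5 and O7 are cleaved last, and ring C is then cut at C2=C3 and at C3–C4.
- Enabling feature: C3 is the lone CH of ring C. It lies between C4, a ketone carbon bonded to ring A, and C2, which carries O1 and ring B and so sits at the oxidation level of a 3,4,5-trimethoxybenzoate ester carbonyl on the O1 phenol. A one-carbon phosphorus ylide can therefore be inserted between a ring A carboxyl derivative and that ortho ester.
- Ring A is a fully substituted benzoate (oxygen at 2,4,6; methoxy at 3,5), traced to phloroglucinol by bromination/copper-catalysed methoxylation and directed lithiation–carboxylation.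
- Forward order: ring A is substituted and carboxylated (steps 1–5), ring B is attached three times as its ester (step 6), the carboxyl is unmasked and silylated (steps 7–8), ring C is closed with the ylide (steps 9–10), and methanolysis frees the two phenols (step 11).
- Stereochemistry: the target is achiral and the C2=C3 bond is endocyclic, so no stereocentre or alkene geometry has to be controlled.

Key step: step 10

Remark: all three ring A phenols are aroylated with the ring B acid chloride, since the two oxygens ortho to the carboxyl are equivalent by symmetry and the surplus esters fall off in the last step; anhydrous phloroglucinol is assumed.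

**Route**

Step 1
Reactants: 1 phloroglucinol
Product: 2 1,3,5-tris(methoxymethoxy)benzene
Conditions: NaH (3.6 equiv), MOMCl (3.6 equiv), DMF, 0 °C → rt
Reagents that add atoms: chloromethyl methyl ether, COCCl
Why: Williamson-type O-alkylation of the trisphenoxide with the hard electrophile MOMCl should give the tris-acetal, whose ethers are stable to base and organolithiums and later direct metalation.

Step 2
Reactants: 2 1,3,5-tris(methoxymethoxy)benzene
Product: 3 2,4-dibromo-1,3,5-tris(methoxymethoxy)benzene
Conditions: NBS (2.05 equiv), MeCN, 0 °C → rt, dark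
Reagents that add atoms: N-bromosuccinimide, O=C1CCC(=O)N1Br
Why: Electrophilic aromatic bromination of a ring in which every C–H is ortho/para to three alkoxy groups should proceed under neutral conditions that spare the acetals, and the three positions are equivalent so only one dibromide can form.

Step 3
Reactants: 3 2,4-dibromo-1,3,5-tris(methoxymethoxy)benzene
Product: 4 2,4-dimethoxy-1,3,5-tris(methoxymethoxy)benzene
Conditions: NaOMe (10 equiv), CuBr (0.2 equiv), EtOAc (cat.), DMF–MeOH, 110 °C
Reagents that add atoms: sodium methoxide, C[O-].[Na+]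
Why: Copper-catalysed Ullmann-type methoxylation of aryl bromides tolerates two ortho alkoxy groups and base-stable MOM ethers, so both C–Br bonds should be exchanged for C–OMe.

Step 4
Reactants: 4 2,4-dimethoxy-1,3,5-tris(methoxymethoxy)benzene
Product: 6 benzyl 3,5-dimethoxy-2,4,6-tris(methoxymethoxy)benzoate, via aryllithium 5 (not isolated)
Conditions: n-BuLi (1.05 equiv), THF, 0 °C; then cannulated into ClCO2Bn (1.5 equiv), THF, −78 °C → rt
Reagents that add atoms: benzyl chloroformate, O=C(Cl)OCc1ccccc1
Why: Directed ortho-metalation removes the only ring proton, which lies between two MOM ethers, and inverse addition of the hindered aryllithium to excess chloroformate at low temperature should stop at the benzoate ester.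

Step 5
Reactants: 6 benzyl 3,5-dimethoxy-2,4,6-tris(methoxymethoxy)benzoate
Product: 7 benzyl 2,4,6-trihydroxy-3,5-dimethoxybenzoate
Conditions: HCl (1.25 M in MeOH), rt → 40 °C, Ar
Reagents that add atoms: none
Why: Acid-catalysed acetal exchange with methanol removes the three MOM groups as dimethoxymethane, while the doubly ortho-substituted benzyl ester resists transesterification and the ring has no free position for alkylation.

Step 6
Reactants: 7 benzyl 2,4,6-trihydroxy-3,5-dimethoxybenzoate; 8 3,4,5-trimethoxybenzoyl chloride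
Product: 9 benzyl 3,5-dimethoxy-2,4,6-tris[(3,4,5-trimethoxybenzoyl)oxy]benzoate
Conditions: 8 (3.6 equiv), Et3N (5 equiv), DMAP (0.3 equiv), CH2Cl2, 0 °C → reflux
Reagents that add atoms: 3,4,5-trimethoxybenzoyl chloride, COc1cc(C(=O)Cl)cc(OC)c1OC
Why: DMAP-catalysed O-acylation with excess acid chloride should esterify all three phenols, including the two hydrogen-bonded ones ortho to the ester, so no hydroxyl has to be differentiated.

Step 7
Reactants: 9 benzyl 3,5-dimethoxy-2,4,6-tris[(3,4,5-trimethoxybenzoyl)oxy]benzoate
Product: 10 3,5-dimethoxy-2,4,6-tris[(3,4,5-trimethoxybenzoyl)oxy]benzoic acid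
Conditions: H2 (1 atm), 10% Pd/C, EtOAc, rt
Reagents that add atoms: none
Why: Catalytic hydrogenolysis cleaves the benzyl ester under neutral conditions and leaves aryl benzoates and aryl methyl ethers untouched.

Step 8
Reactants: 10 3,5-dimethoxy-2,4,6-tris[(3,4,5-trimethoxybenzoyl)oxy]benzoic acid
Product: 11 tert-butyldimethylsilyl 3,5-dimethoxy-2,4,6-tris[(3,4,5-trimethoxybenzoyl)oxy]benzoate
Conditions: TBSCl (1.2 equiv), Et3N (1.5 equiv), CH2Cl2, 0 °C → rt; filtered under Ar, concentrated, used crude
Reagents that add atoms: tert-butyldimethylsilyl chloride, CC(C)(C)[Si](C)(C)Cl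
Why: O-silylation of the carboxylate, whose oxygen lies outside the shielding of the ortho groups, gives the silyl ester with a non-nucleophilic base that should not cleave the aryl esters.

Step 9
Reactants: 12 methyltriphenylphosphonium bromide
Product: 15 (trimethylsilyl)methylenetriphenylphosphorane, via methylenetriphenylphosphorane 13 (not isolated), via (trimethylsilylmethyl)triphenylphosphonium chloride 14 (not isolated)
Conditions: n-BuLi (1.0 equiv), THF, 0 °C; Me3SiCl (0.5 equiv), 0 °C → rt; filtered under Ar, THF solution used in step 10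
Reagents that add atoms: chlorotrimethylsilane, C[Si](C)(C)Cl
Why: Wittig ylide formation by deprotonation is followed by C-silylation and transylidation, in which the second equivalent of the methylene ylide deprotonates the more acidic silylmethylphosphonium salt.

Step 10
Reactants: 11 tert-butyldimethylsilyl 3,5-dimethoxy-2,4,6-tris[(3,4,5-trimethoxybenzoyl)oxy]benzoate; 15 (trimethylsilyl)methylenetriphenylphosphorane
Product: 17 6,8-dimethoxy-5,7-bis[(3,4,5-trimethoxybenzoyl)oxy]-2-(3,4,5-trimethoxyphenyl)-4H-chromen-4-one, via acyl ylide 16 (not isolated)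
Conditions: 15 (1.1 equiv, added slowly), THF, 0 °C → reflux
Reagents that add atoms: (trimethylsilyl)methylenetriphenylphosphorane, C[Si](C)(C)C=P(c1ccccc1)(c1ccccc1)c1ccccc1
Why: The ylide carbon of 15 acylates at the silyl ester carbonyl of 11, and the departing silanolate takes the C-silyl group with it as the disiloxane, so the stabilised aroylmethylene phosphorane 16 forms irreversibly (C4–C3 bond). On heating, the ylide carbon of 16 adds to the carbonyl of an ortho 3,4,5-trimethoxybenzoate in a 6-exo-trig mode, and the oxaphosphetane collapses with loss of Ph3P=O to the C2=C3 bond, closing ring C by intramolecular Wittig olefination of an ester. The closest known reaction is the chromone and flavone synthesis from silyl esters of O-acyl- and O-aroylsalicylic acids with this same ylide. No stereocentre is formed. The selectivity needed is attack at the silyl ester in preference to the three aryl esters; this rests on the silyloxy leaving group that makes only that acylation irreversible, on the deactivation of the aryl ester carbonyls by their electron-rich trimethoxyphenyl rings, and on slow addition of a slight excess of ylide at 0 °C. The two ortho esters are equivalent by symmetry, so either closure gives the same flavone.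

Step 11
Reactants: 17 6,8-dimethoxy-5,7-bis[(3,4,5-trimethoxybenzoyl)oxy]-2-(3,4,5-trimethoxyphenyl)-4H-chromen-4-one
Product: 18 5,7-dihydroxy-6,8-dimethoxy-2-(3,4,5-trimethoxyphenyl)-4H-chromen-4-one
Conditions: K2CO3 (3 equiv), MeOH–THF, rt; then 1 M HCl
Reagents that add atoms: none
Why: Base-mediated methanolysis (transesterification) of the two aryl esters frees the 5- and 7-hydroxyls, the flavone core and methyl ethers are stable to carbonate at room temperature, and a Wessely–Moser-type ring isomerisation would be degenerate because C6 and C8 carry the same group.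

**Compound list**

1 | phloroglucinol | Oc1cc(O)cc(O)c1 | starting material
2 | 1,3,5-tris(methoxymethoxy)benzene | COCOc1cc(OCOC)cc(OCOC)c1 | intermediate
3 | 2,4-dibromo-1,3,5-tris(methoxymethoxy)benzene | COCOc1cc(OCOC)c(Br)c(OCOC)c1Br | intermediate
4 | 2,4-dimethoxy-1,3,5-tris(methoxymethoxy)benzene | COCOc1cc(OCOC)c(OC)c(OCOC)c1OC | intermediate
5 | [3,5-dimethoxy-2,4,6-tris(methoxymethoxy)phenyl]lithium | [Li]c1c(OCOC)c(OC)c(OCOC)c(OC)c1OCOC | intermediate
6 | benzyl 3,5-dimethoxy-2,4,6-tris(methoxymethoxy)benzoate | O=C(OCc1ccccc1)c1c(OCOC)c(OC)c(OCOC)c(OC)c1OCOC | intermediate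
7 | benzyl 2,4,6-trihydroxy-3,5-dimethoxybenzoate | O=C(OCc1ccccc1)c1c(O)c(OC)c(O)c(OC)c1O | intermediate
8 | 3,4,5-trimethoxybenzoyl chloride | COc1cc(C(=O)Cl)cc(OC)c1OC | starting material
9 | benzyl 3,5-dimethoxy-2,4,6-tris[(3,4,5-trimethoxybenzoyl)oxy]benzoate | O=C(OCc1ccccc1)c1c(OC(=O)c2cc(OC)c(OC)c(OC)c2)c(OC)c(OC(=O)c2cc(OC)c(OC)c(OC)c2)c(OC)c1OC(=O)c1cc(OC)c(OC)c(OC)c1 | intermediate
10 | 3,5-dimethoxy-2,4,6-tris[(3,4,5-trimethoxybenzoyl)oxy]benzoic acid | OC(=O)c1c(OC(=O)c2cc(OC)c(OC)c(OC)c2)c(OC)c(OC(=O)c2cc(OC)c(OC)c(OC)c2)c(OC)c1OC(=O)c1cc(OC)c(OC)c(OC)c1 | intermediate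
11 | tert-butyldimethylsilyl 3,5-dimethoxy-2,4,6-tris[(3,4,5-trimethoxybenzoyl)oxy]benzoate | CC(C)(C)[Si](C)(C)OC(=O)c1c(OC(=O)c2cc(OC)c(OC)c(OC)c2)c(OC)c(OC(=O)c2cc(OC)c(OC)c(OC)c2)c(OC)c1OC(=O)c1cc(OC)c(OC)c(OC)c1 | intermediate
12 | methyltriphenylphosphonium bromide | C[P+](c1ccccc1)(c1ccccc1)c1ccccc1.[Br-] | starting material
13 | methylenetriphenylphosphorane | C=P(c1ccccc1)(c1ccccc1)c1ccccc1 | intermediate
14 | (trimethylsilylmethyl)triphenylphosphonium chloride | C[Si](C)(C)C[P+](c1ccccc1)(c1ccccc1)c1ccccc1.[Cl-] | intermediate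
15 | (trimethylsilyl)methylenetriphenylphosphorane | C[Si](C)(C)C=P(c1ccccc1)(c1ccccc1)c1ccccc1 | intermediate
16 | 1-{3,5-dimethoxy-2,4,6-tris[(3,4,5-trimethoxybenzoyl)oxy]phenyl}-2-(triphenylphosphoranylidene)ethan-1-one (acyl ylide) | O=C(C=P(c1ccccc1)(c1ccccc1)c1ccccc1)c1c(OC(=O)c2cc(OC)c(OC)c(OC)c2)c(OC)c(OC(=O)c2cc(OC)c(OC)c(OC)c2)c(OC)c1OC(=O)c1cc(OC)c(OC)c(OC)c1 | intermediate
17 | 6,8-dimethoxy-5,7-bis[(3,4,5-trimethoxybenzoyl)oxy]-2-(3,4,5-trimethoxyphenyl)-4H-chromen-4-one | COc1cc(-c2cc(=O)c3c(OC(=O)c4cc(OC)c(OC)c(OC)c4)c(OC)c(OC(=O)c4cc(OC)c(OC)c(OC)c4)c(OC)c3o2)cc(OC)c1OC | intermediate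
18 | 5,7-dihydroxy-6,8-dimethoxy-2-(3,4,5-trimethoxyphenyl)-4H-chromen-4-one (5,7-dihydroxy-6,8,3',4',5'-pentamethoxyflavone) | COc1cc(-c2cc(=O)c3c(O)c(OC)c(O)c(OC)c3o2)cc(OC)c1OC | target

**Step count and risks**

Total step count: 11. Longest linear sequence: 10 steps (steps 1–8, 10 and 11); step 9 is a one-step side branch that supplies the ylide.

Steps most likely to fail:

1. Step 10. The silyl ester carbonyl is shielded by two ortho aroyloxy groups, so the bulky silyl ylide may instead attack the aryl ester carbonyls, causing acyl transfer and release of phenoxide, or the ester olefination may be sluggish. The fallback sets out from acid 10 and comes back at 17. Acid 10 would be treated with oxalyl chloride and catalytic DMF in CH2Cl2 to give 3,5-dimethoxy-2,4,6-tris[(3,4,5-trimethoxybenzoyl)oxy]benzoyl chloride F1. This far more electrophilic acyl donor would be added at −78 °C in THF to two equivalents of the smaller ylide 13, made as in step 9 without the silyl chloride. C-acylation should give (2-{3,5-dimethoxy-2,4,6-tris[(3,4,5-trimethoxybenzoyl)oxy]phenyl}-2-oxoethyl)triphenylphosphonium chloride F2, which the second equivalent of 13 deprotonates to acyl ylide 16. Heating 16 in toluene closes ring C to 17. This route also bypasses the moisture-sensitive silyl ester of step 8.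

2. Step 3. The twofold methoxylation at positions flanked by two alkoxy groups may stall after one substitution or lose bromine reductively. The fallback sets out from 2 and comes back at 4, bypassing step 2 as well. Compound 2 would be lithiated (n-BuLi, THF, 0 °C) to [2,4,6-tris(methoxymethoxy)phenyl]lithium F3 and trapped with B(OMe)3 as dimethyl [2,4,6-tris(methoxymethoxy)phenyl]boronate F4. Oxidation with H2O2/NaOH gives 2,4,6-tris(methoxymethoxy)phenol F5, and methylation (MeI, K2CO3, acetone) gives 2-methoxy-1,3,5-tris(methoxymethoxy)benzene F6. A second round of the same operations passes through [3-methoxy-2,4,6-tris(methoxymethoxy)phenyl]lithium F7, dimethyl [3-methoxy-2,4,6-tris(methoxymethoxy)phenyl]boronate F8 and 3-methoxy-2,4,6-tris(methoxymethoxy)phenol F9. Methylation of F9 gives 4.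

3. Step 4. The aryllithium may add a second time to the ester it has just formed, or residual butyllithium may consume the chloroformate. The fallback sets out from 4 and comes back at 6. Aryllithium 5, generated as in step 4, would be quenched with dry CO2 to give lithium 3,5-dimethoxy-2,4,6-tris(methoxymethoxy)benzoate F10, which cannot over-add. After exchange of the solvent for DMF, the carboxylate would be O-alkylated with benzyl bromide at 50 °C to give 6 without any acidic work-up that could endanger the MOM ethers.

Further compounds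
F1 | step 10 | 3,5-dimethoxy-2,4,6-tris[(3,4,5-trimethoxybenzoyl)oxy]benzoyl chloride | ClC(=O)c1c(OC(=O)c2cc(OC)c(OC)c(OC)c2)c(OC)c(OC(=O)c2cc(OC)c(OC)c(OC)c2)c(OC)c1OC(=O)c1cc(OC)c(OC)c(OC)c1
F2 | step 10 | (2-{3,5-dimethoxy-2,4,6-tris[(3,4,5-trimethoxybenzoyl)oxy]phenyl}-2-oxoethyl)triphenylphosphonium chloride | O=C(C[P+](c1ccccc1)(c1ccccc1)c1ccccc1)c1c(OC(=O)c2cc(OC)c(OC)c(OC)c2)c(OC)c(OC(=O)c2cc(OC)c(OC)c(OC)c2)c(OC)c1OC(=O)c1cc(OC)c(OC)c(OC)c1.[Cl-]
F3 | step 3 | [2,4,6-tris(methoxymethoxy)phenyl]lithium | [Li]c1c(OCOC)cc(OCOC)cc1OCOC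
F4 | step 3 | dimethyl [2,4,6-tris(methoxymethoxy)phenyl]boronate | COB(OC)c1c(OCOC)cc(OCOC)cc1OCOC
F5 | step 3 | 2,4,6-tris(methoxymethoxy)phenol | Oc1c(OCOC)cc(OCOC)cc1OCOC
F6 | step 3 | 2-methoxy-1,3,5-tris(methoxymethoxy)benzene | COc1c(OCOC)cc(OCOC)cc1OCOC
F7 | step 3 | [3-methoxy-2,4,6-tris(methoxymethoxy)phenyl]lithium | [Li]c1c(OCOC)c(OC)c(OCOC)cc1OCOC
F8 | step 3 | dimethyl [3-methoxy-2,4,6-tris(methoxymethoxy)phenyl]boronate | COB(OC)c1c(OCOC)c(OC)c(OCOC)cc1OCOC
F9 | step 3 | 3-methoxy-2,4,6-tris(methoxymethoxy)phenol | Oc1c(OCOC)c(OC)c(OCOC)cc1OCOC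
F10 | step 4 | lithium 3,5-dimethoxy-2,4,6-tris(methoxymethoxy)benzoate | [Li+].[O-]C(=O)c1c(OCOC)c(OC)c(OCOC)c(OC)c1OCOC
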